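(The earlier runs and the new flask were generated by integration with made-up constants; scatter was added.)

Epsilon's readings suggest that its catalyst fails. Its activity, meaning target gained per hour over the starting material present and corrected for the growing volume, reads 0.637 h⁻¹ in the first window and 0.634 h⁻¹ in the next, about the same. Between the last two readings it has dropped to 0.193 h⁻¹. The activity holds and then falls, which does not look like a loss steady in time, so I suppose the catalyst dies by meeting target.

| flask | starting material | free catalyst | temperature | remark | time |
|---|---|---|---|---|---|
| beta | 1.6 M (fed, over 15 h) | 4.1 mM | 0 °C | run made earlier; the fed solution adds 1.0 times the starting volume |  |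
| epsilon | 1.6 M (fed, over 15 h) | 6.4 mM | 22 °C | run made earlier; the fed solution adds 1.0 times the starting volume |  |
| alpha | 0.80 M (fed, over 15 h) | 2.9 mM | 0 °C | run made earlier; the fed solution adds 1.0 times the starting volume |  |
| red | 1.6 M (fed, over 15 h) | 2.9 mM |  | at −10 °C until 15 h, from then on at 30 °C; the fed solution adds 1.0 times the starting volume | 40 h |
| green | 1.6 M (fed, over 15 h) | 2.9 mM |  | at 30 °C throughout; the fed solution adds 1.0 times the starting volume | 40 h |

- beta (time / h: target / %, starting material / %): 2.00: 0, 12.7; 4.00: 2.9, 23.6; 8.00: 7.1, 46.9; 12.0: 14.4, 66.9; 25.0: 33.6, 66.9
- epsilon (time / h: target / %, starting material / %): 0.667: 0.7, 3.6; 1.33: 2.6, 6.0; 2.50: 7.4, 8.6; 4.00: 14.2, 12.5; 8.00: 25.6, 28.8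
- alpha (time / h: target / %, starting material / %): 2.50: 1.3, 16.0; 6.00: 3.0, 37.7; 12.0: 10.4, 69.7; 20.0: 20.9, 78.3; 25.0: 27.3, 71.9

(standard deviation of a reading: 0.5 percentage points)

- every charge counts on the volume at the start, and the solution that is fed holds the whole dose
- a reading or a percentage of target counts all its forms, free or not
- percentages count the whole charge, also what has not yet gone in

- which of the two ends with the higher amount of target, in percent of the starting material charged ("neither" if they lie within 2 percentage points) (red / green / neither)
- target at the end, in percent of the starting material charged, red
- target at the end, in percent of the starting material charged, green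

If target forms at a rate set by starting material times catalyst, and catalyst dies at a rate set by catalyst times target, then dividing one by the other removes both clock and volume. With starting material held steady, target squared then equals 2 times the ratio, times starting material, times catalyst lost, all per starting volume. In its last window epsilon reads a loss of 69.7% of its catalyst, with starting material read at 12.5% at the start of that window, and with the mean target of the window that gives 56.9 for the budget ratio, the rate constant for making target over that for losing catalyst (a selectivity factor). I assume it unchanged at 30 °C.

Green's activity, scaled from beta and epsilon, comes to 0.648 h⁻¹, close to epsilon's, so I assume that green's catalyst is lost with starting material standing at the same share as in epsilon, which gives 16.1%. For red I assume that the catalyst lasts through the cold feed and is lost with the charge fully fed, and the first pass gives 45.4%. The weak link is holding red's starting material constant. Taking instead the mean of red's starting material before and after the conversion gives 40.5%.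

The forecast says red, with 36% (24% to 52%) for red and 6% (3% to 14%) for green, whose catalyst “dies before much starting material has been fed”; my green stands higher.

Red ends at 38.5% and green at 17.2%.

    starting material + free catalyst → free catalyst + target (k = 4.20 M⁻¹ h⁻¹, Ea = 65.0 kJ mol⁻¹)
    free catalyst + target → spent catalyst (k = 0.0410 M⁻¹ h⁻¹, Ea = 75.0 kJ mol⁻¹)
    crystals ⇌ target, rate k3*(cs3 - [target]) while solid is left; crystals form when [target] > cs3 (solubility = 0.880 M, k = 7.30 h⁻¹)
    (constants at −10 °C)

At 40.0 h red holds 0% free catalyst beside 61.3% starting material. A neighbour, green's flask held at 5 °C, has 87.1% of its catalyst spent at 40.0 h. The budget ratio with that loss gives 38.1%, and the flask holds 40.2% target.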